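**Retrosynthetic overview**
- The target is cut at both aryl–CH bonds of the 6-methylheptylidene bridge: two identical 8-acyl-5,7-dihydroxy-2,2-dimethylchromans plus 6-methylheptanal, joined last by aldol-type hydroxyalkylation, dehydration to an ortho-quinone methide and Michael addition of the second arene.
- The chroman ketone comes from an 8-bromo-5,7-bis(benzyloxy)-2,2-dimethylchroman (as its aryllithium) and the Weinreb amide of (R)-2-methylbutanoic acid.
- The (R) centre is set by Evans methylation of an N-butanoyl (R)-4-benzyloxazolidinone.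
- The bromochroman comes from phloroglucinol and 3-methylbut-2-enoic acid by way of the chromanone, O-benzylation, removal of the C4 carbonyl and bromination at C8.
- Ring order: the benzene rings are bought; the pyran ring of each half is closed in step 1; no ring is formed afterwards.

Assumption: 6-methylheptan-1-ol and (R)-4-benzyl-1,3-oxazolidin-2-one are taken as inexpensive catalogue chemicals; the bridging CH carries two identical (R) arms and is therefore not a stereocentre.

**Route**

Step 1
Reactants: 1 phloroglucinol; 2 3-methylbut-2-enoic acid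
Product: 3 5,7-dihydroxy-2,2-dimethylchroman-4-one
Conditions: P2O5/MeSO3H, 70 °C
Reagents that add atoms: none
Why: Friedel–Crafts acylation of the symmetrical triol followed by intramolecular oxa-Michael ring closure can give only this chromanone.

Step 2
Reactants: 3 5,7-dihydroxy-2,2-dimethylchroman-4-one
Product: 4 5,7-bis(benzyloxy)-2,2-dimethylchroman-4-one
Conditions: BnBr (2.6 equiv), K2CO3 (3 equiv), DMF, 70 °C
Reagents that add atoms: benzyl bromide (BrCc1ccccc1)
Why: Williamson ether synthesis; the chelated 5-OH reacts more slowly but is driven through by heat and excess bromide.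

Step 3
Reactants: 4 5,7-bis(benzyloxy)-2,2-dimethylchroman-4-one
Product: 5 5,7-bis(benzyloxy)-2,2-dimethylchroman-4-ol (racemic)
Conditions: NaBH4 (2 equiv), THF/MeOH 1:1, 0 °C → rt
Reagents that add atoms: none
Why: Hydride reduction of the aryl ketone; the new C4 carbinol centre is racemic and is erased in step 4.

Step 4
Reactants: 5 5,7-bis(benzyloxy)-2,2-dimethylchroman-4-ol
Product: 6 5,7-bis(benzyloxy)-2,2-dimethylchroman
Conditions: Et3SiH (3 equiv), CF3CO2H (3 equiv), CH2Cl2, −20 → 0 °C
Reagents that add atoms: none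
Why: Ionic hydrogenation; the benzylic cation, stabilised by three ring oxygens, forms under mild acid and takes hydride from the silane, and the benzyl ethers survive.

Step 5
Reactants: 6 5,7-bis(benzyloxy)-2,2-dimethylchroman
Product: 7 5,7-bis(benzyloxy)-8-bromo-2,2-dimethylchroman
Conditions: NBS (1.0 equiv), CH2Cl2, −40 → 0 °C, dark
Reagents that add atoms: N-bromosuccinimide (O=C1CCC(=O)N1Br)
Why: Electrophilic aromatic bromination; C8 (between ring O1 and one OBn) is less hindered than C6 (between two OBn) and is the site attacked in analogous 5,7-bis(benzyloxy)flavans, to be confirmed by NOE from the remaining aryl H to both OCH2Ph groups.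

Step 6
Reactants: 8 (4R)-4-benzyl-1,3-oxazolidin-2-one; 9 butanoyl chloride
Product: 11 (4R)-4-benzyl-3-butanoyl-1,3-oxazolidin-2-one, via N-lithio oxazolidinone 10 (not isolated)
Conditions: n-BuLi (1.0 equiv), THF, −78 °C; then 9 (1.1 equiv), −78 → 0 °C
Reagents that add atoms: n-butyllithium ([Li]CCCC)
Why: N-acylation of the lithiated carbamate by the acid chloride is the standard, clean entry to Evans imides.

Step 7
Reactants: 11 (4R)-4-benzyl-3-butanoyl-1,3-oxazolidin-2-one
Product: 13 (4R)-4-benzyl-3-[(2R)-2-methylbutanoyl]-1,3-oxazolidin-2-one, via sodium Z-enolate 12 (not isolated)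
Conditions: NaN(SiMe3)2 (1.1 equiv), THF, −78 °C; MeI (4 equiv), −78 → −40 °C; chromatography to one diastereomer
Reagents that add atoms: iodomethane (CI); sodium hexamethyldisilazide (C[Si](C)(C)N([Na])[Si](C)(C)C)
Why: Evans asymmetric alkylation; the chelated Z-enolate is methylated on the face away from the benzyl group, which with the (R) auxiliary gives the (2R) centre (about 10:1, minor diastereomer removed).

Step 8
Reactants: 13 (4R)-4-benzyl-3-[(2R)-2-methylbutanoyl]-1,3-oxazolidin-2-one
Product: 15 (2R)-2-methylbutanoic acid, via lithium peroxycarboxylate 14 (not isolated)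
Conditions: LiOH·H2O (2 equiv), 30% aq H2O2 (4 equiv), THF/H2O 3:1, 0 °C; aq Na2SO3; HCl to pH 2
Reagents that add atoms: hydrogen peroxide (OO); lithium hydroxide ([Li+].[OH-])
Why: Hydroperoxide cleaves the exocyclic imide carbonyl selectively at 0 °C without epimerising the α-centre, and sulfite reduces the peracid salt to the acid.

Step 9
Reactants: 15 (2R)-2-methylbutanoic acid
Product: 17 (2R)-N-methoxy-N,2-dimethylbutanamide, via acyl imidazole 16 (not isolated)
Conditions: CDI (1.1 equiv), CH2Cl2, 0 °C → rt; then MeNH(OMe)·HCl (1.3 equiv), rt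
Reagents that add atoms: N,O-dimethylhydroxylamine hydrochloride (CNOC.Cl); 1,1'-carbonyldiimidazole (O=C(n1ccnc1)n1ccnc1)
Why: Amide coupling through the acyl imidazole uses no strong base, so the α-centre is retained in the Weinreb amide.

Step 10
Reactants: 7 5,7-bis(benzyloxy)-8-bromo-2,2-dimethylchroman; 17 (2R)-N-methoxy-N,2-dimethylbutanamide
Product: 20 (2R)-1-[5,7-bis(benzyloxy)-2,2-dimethylchroman-8-yl]-2-methylbutan-1-one, via aryllithium 18 (not isolated), via lithium hemiaminal 19 (not isolated)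
Conditions: n-BuLi (1.0 equiv), THF, −78 °C, 15 min; then 17 (1.3 equiv), −78 → −20 °C; 1 M aq HCl quench
Reagents that add atoms: n-butyllithium ([Li]CCCC)
Why: Bromine–lithium exchange fixes the metal at C8, and the Weinreb ketone synthesis holds the chelated tetrahedral adduct until the cold quench, so there is no over-addition and the ketone never meets base.

Step 11
Reactants: 20 (2R)-1-[5,7-bis(benzyloxy)-2,2-dimethylchroman-8-yl]-2-methylbutan-1-one
Product: 21 (2R)-1-(5,7-dihydroxy-2,2-dimethylchroman-8-yl)-2-methylbutan-1-one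
Conditions: H2 (1 atm), 10% Pd/C, EtOAc, rt
Reagents that add atoms: none
Why: Hydrogenolysis of the two benzyl ethers under neutral conditions leaves the hindered, chelated aryl ketone and its α-centre untouched.

Step 12
Reactants: 22 6-methylheptan-1-ol
Product: 23 6-methylheptanal
Conditions: TEMPO (10 mol %), PhI(OAc)2 (1.1 equiv), CH2Cl2, rt
Reagents that add atoms: none
Why: TEMPO-catalysed oxidation of a primary alcohol stops cleanly at the aldehyde.

Step 13
Reactants: 21 (2R)-1-(5,7-dihydroxy-2,2-dimethylchroman-8-yl)-2-methylbutan-1-one (2.1 equiv); 23 6-methylheptanal (1.0 equiv)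
Product: 26 6,6'-(6-methylheptane-1,1-diyl)bis{5,7-dihydroxy-2,2-dimethyl-8-[(2R)-2-methylbutanoyl]chroman}, via benzylic carbinol 24 (not isolated), via ortho-quinone methide 25 (not isolated)
Conditions: TsOH·H2O (10 mol %), CH2Cl2, rt → 40 °C
Reagents that add atoms: none
Why: Acid-catalysed aldol-type hydroxyalkylation at C6 (the only free ring carbon, the carbon of a vinylogous enol) gives 24, dehydration gives 25, and Michael addition of a second molecule of 21 closes the bridge; the bridging carbon bears two identical (R) arms and is not a stereocentre, and dilute acid at this temperature does not enolise the chelated ketones.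

**Compound list**

1 | phloroglucinol (benzene-1,3,5-triol) | Oc1cc(O)cc(O)c1 | starting material
2 | 3-methylbut-2-enoic acid | CC(C)=CC(=O)O | starting material
3 | 5,7-dihydroxy-2,2-dimethylchroman-4-one | CC1(C)CC(=O)c2c(O)cc(O)cc2O1 | intermediate
4 | 5,7-bis(benzyloxy)-2,2-dimethylchroman-4-one | CC1(C)CC(=O)c2c(OCc3ccccc3)cc(OCc3ccccc3)cc2O1 | intermediate
5 | 5,7-bis(benzyloxy)-2,2-dimethylchroman-4-ol (racemic) | CC1(C)CC(O)c2c(OCc3ccccc3)cc(OCc3ccccc3)cc2O1 | intermediate
6 | 5,7-bis(benzyloxy)-2,2-dimethylchroman | CC1(C)CCc2c(OCc3ccccc3)cc(OCc3ccccc3)cc2O1 | intermediate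
7 | 5,7-bis(benzyloxy)-8-bromo-2,2-dimethylchroman | CC1(C)CCc2c(OCc3ccccc3)cc(OCc3ccccc3)c(Br)c2O1 | intermediate
8 | (4R)-4-benzyl-1,3-oxazolidin-2-one | O=C1N[C@H](Cc2ccccc2)CO1 | starting material
9 | butanoyl chloride | CCCC(Cl)=O | starting material
10 | N-lithio derivative of 8 (not isolated) | [Li]N1[C@H](Cc2ccccc2)COC1=O | intermediate
11 | (4R)-4-benzyl-3-butanoyl-1,3-oxazolidin-2-one | CCCC(=O)N1[C@H](Cc2ccccc2)COC1=O | intermediate
12 | sodium Z-enolate of 11 (not isolated) | CC/C=C(\O[Na])N1[C@H](Cc2ccccc2)COC1=O | intermediate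
13 | (4R)-4-benzyl-3-[(2R)-2-methylbutanoyl]-1,3-oxazolidin-2-one | CC[C@@H](C)C(=O)N1[C@H](Cc2ccccc2)COC1=O | intermediate
14 | lithium (2R)-2-methylbutaneperoxoate (not isolated) | [Li+].CC[C@@H](C)C(=O)O[O-] | intermediate
15 | (2R)-2-methylbutanoic acid | CC[C@@H](C)C(=O)O | intermediate
16 | (2R)-1-(imidazol-1-yl)-2-methylbutan-1-one (not isolated) | CC[C@@H](C)C(=O)n1ccnc1 | intermediate
17 | (2R)-N-methoxy-N,2-dimethylbutanamide | CC[C@@H](C)C(=O)N(C)OC | intermediate
18 | [5,7-bis(benzyloxy)-2,2-dimethylchroman-8-yl]lithium (not isolated) | [Li]c1c(OCc2ccccc2)cc(OCc2ccccc2)c2CCC(C)(C)Oc12 | intermediate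
19 | lithium (2R)-1-[5,7-bis(benzyloxy)-2,2-dimethylchroman-8-yl]-1-[methoxy(methyl)amino]-2-methylbutan-1-olate (not isolated; hemiaminal carbon unassigned) | CC[C@@H](C)C(O[Li])(N(C)OC)c1c(OCc2ccccc2)cc(OCc2ccccc2)c2CCC(C)(C)Oc12 | intermediate
20 | (2R)-1-[5,7-bis(benzyloxy)-2,2-dimethylchroman-8-yl]-2-methylbutan-1-one | CC[C@@H](C)C(=O)c1c(OCc2ccccc2)cc(OCc2ccccc2)c2CCC(C)(C)Oc12 | intermediate
21 | (2R)-1-(5,7-dihydroxy-2,2-dimethylchroman-8-yl)-2-methylbutan-1-one | CC[C@@H](C)C(=O)c1c(O)cc(O)c2CCC(C)(C)Oc12 | intermediate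
22 | 6-methylheptan-1-ol | CC(C)CCCCCO | starting material
23 | 6-methylheptanal | CC(C)CCCCC=O | intermediate
24 | (2R)-1-[5,7-dihydroxy-6-(1-hydroxy-6-methylheptyl)-2,2-dimethylchroman-8-yl]-2-methylbutan-1-one (not isolated; carbinol epimers) | CC[C@@H](C)C(=O)c1c(O)c(C(O)CCCCC(C)C)c(O)c2CCC(C)(C)Oc12 | intermediate
25 | 5-hydroxy-2,2-dimethyl-8-[(2R)-2-methylbutanoyl]-6-(6-methylheptylidene)-3,4-dihydro-2H-chromen-7(6H)-one (ortho-quinone methide, not isolated) | CC[C@@H](C)C(=O)C1=C2OC(C)(C)CCC2=C(O)C(=CCCCCC(C)C)C1=O | intermediate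
26 | 6,6'-(6-methylheptane-1,1-diyl)bis{5,7-dihydroxy-2,2-dimethyl-8-[(2R)-2-methylbutanoyl]chroman} | CC[C@@H](C)C(=O)c1c(O)c(C(CCCCC(C)C)c2c(O)c3c(c(C(=O)[C@H](C)CC)c2O)OC(C)(C)CC3)c(O)c2c1OC(C)(C)CC2 | target

**Summary**

Total steps: 13. Longest linear sequence: 8 steps (1, 2, 3, 4, 5, 10, 11, 13).

Steps most likely to fail:

Step 5 (regiochemistry of bromination, C8 against C6). The fallback sets out from phloroglucinol 1 and amide 17 and comes back at 21; it acylates a symmetrical ring before the pyran is closed. Phloroglucinol 1 with MOMCl and i-Pr2NEt gives 1,3,5-tris(methoxymethoxy)benzene F1. n-BuLi in THF at 0 °C metalates between two acetal oxygens to give 2,4,6-tris(methoxymethoxy)phenyllithium F2. Addition to 17 gives the lithium hemiaminal adduct F3 and, after quench, (2R)-2-methyl-1-[2,4,6-tris(methoxymethoxy)phenyl]butan-1-one F4. HCl in MeOH removes the three acetals to give (2R)-2-methyl-1-(2,4,6-trihydroxyphenyl)butan-1-one F5. 2-Methylbut-3-en-2-ol with BF3·OEt2 in dioxane alkylates a free ring carbon and closes the pyran to give 21 together with (2R)-1-(5,7-dihydroxy-2,2-dimethylchroman-6-yl)-2-methylbutan-1-one F6. The two isomers are separated on silica and 21 is assigned by HMBC.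

Step 10 (hindered aryllithium with an α-branched amide; the ortho-lithiated benzyl ether must stay cold). The fallback sets out from acid 15 and bromide 7 (through aryllithium 18) and comes back at 20. LiAlH4 reduces 15 to (2R)-2-methylbutan-1-ol F7. TEMPO/PhI(OAc)2 gives (2R)-2-methylbutanal F8, used at once as a cold solution. Aryllithium 18 adds to this more reactive electrophile at −78 °C to give (2R)-1-[5,7-bis(benzyloxy)-2,2-dimethylchroman-8-yl]-2-methylbutan-1-ol F9 as a mixture of carbinol epimers. Dess–Martin periodinane oxidises both epimers to 20.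

Step 13 (aldehyde self-condensation or incomplete second arylation). The fallback sets out from 21 and 23 and comes back at 26, forming the two aryl–CH bonds in separate operations. 21, 23 and morpholine (1 equiv each, EtOH, rt) give the Mannich base (2R)-1-{5,7-dihydroxy-2,2-dimethyl-6-[6-methyl-1-(morpholin-4-yl)heptyl]chroman-8-yl}-2-methylbutan-1-one F10, which is isolated. Heating F10 with a second equivalent of 21 (toluene, AcOH 1 equiv, 80 °C) expels morpholine to regenerate ortho-quinone methide 25 with no free aldehyde present, and Michael addition of 21 gives 26.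

**Further compounds**

F1 | step 5 | 1,3,5-tris(methoxymethoxy)benzene | COCOc1cc(OCOC)cc(OCOC)c1
F2 | step 5 | 2,4,6-tris(methoxymethoxy)phenyllithium | [Li]c1c(OCOC)cc(OCOC)cc1OCOC
F3 | step 5 | lithium (2R)-1-[methoxy(methyl)amino]-2-methyl-1-[2,4,6-tris(methoxymethoxy)phenyl]butan-1-olate | CC[C@@H](C)C(O[Li])(N(C)OC)c1c(OCOC)cc(OCOC)cc1OCOC
F4 | step 5 | (2R)-2-methyl-1-[2,4,6-tris(methoxymethoxy)phenyl]butan-1-one | CC[C@@H](C)C(=O)c1c(OCOC)cc(OCOC)cc1OCOC
F5 | step 5 | (2R)-2-methyl-1-(2,4,6-trihydroxyphenyl)butan-1-one | CC[C@@H](C)C(=O)c1c(O)cc(O)cc1O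
F6 | step 5 | (2R)-1-(5,7-dihydroxy-2,2-dimethylchroman-6-yl)-2-methylbutan-1-one | CC[C@@H](C)C(=O)c1c(O)cc2OC(C)(C)CCc2c1O
F7 | step 10 | (2R)-2-methylbutan-1-ol | CC[C@@H](C)CO
F8 | step 10 | (2R)-2-methylbutanal | CC[C@@H](C)C=O
F9 | step 10 | (2R)-1-[5,7-bis(benzyloxy)-2,2-dimethylchroman-8-yl]-2-methylbutan-1-ol | CC[C@@H](C)C(O)c1c(OCc2ccccc2)cc(OCc2ccccc2)c2CCC(C)(C)Oc12
F10 | step 13 | (2R)-1-{5,7-dihydroxy-2,2-dimethyl-6-[6-methyl-1-(morpholin-4-yl)heptyl]chroman-8-yl}-2-methylbutan-1-one | CC[C@@H](C)C(=O)c1c(O)c(C(CCCCC(C)C)N2CCOCC2)c(O)c2CCC(C)(C)Oc12
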